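At 10 min the flasks eta, alpha, delta and gamma are read for single product, in percent of the starting material charged.

| flask | starting material | partner | remark | time |
|---|---|---|---|---|
| north-east | 0.10 M | 0.028 M | run made earlier |  |
| north-west | 0.10 M | 0.14 M | run made earlier |  |
| eta | 0.20 M | 0.120 M |  | 10 min |
| alpha | 0.10 M | 0.0800 M |  | 10 min |
| delta | 0.060 M | 0.0250 M |  | 10 min |
| gamma | 0.15 M | 0.120 M |  | 10 min |

| run | time / min | single product / % | starting material / % |
|---|---|---|---|
| north-east | 0.500 | 3.8 | 97.4 |
| north-east | 1.00 | 4.6 | 95.4 |
| north-east | 2.00 | 7.0 | 90.9 |
| north-east | 4.00 | 10.5 | 86.0 |
| north-east | 8.00 | 12.9 | 80.3 |
| north-west | 1.33 | 23.6 | 73.1 |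
| north-west | 3.00 | 37.8 | 52.8 |
| north-west | 4.00 | 42.4 | 45.5 |
| north-west | 6.00 | 45.3 | 33.5 |
| north-west | 8.00 | 44.5 | 26.0 |

(each reading ± 0.5 percentage points)

* all flasks from highest to lowest amount of single product, in percent of the starting material charged, at 10 min (eta / alpha / delta / gamma)
* the amount of single product, in percent of the starting material charged of the flask you put first, at 10 min
* the amount of single product, in percent of the starting material charged of the flask you put last, at 10 min

- the numbers in the tables scatter with a standard deviation of 0.5 percentage points
- candidate steps: starting material + partner -> single product + released group; starting material + partner -> other mono adduct + released group; partner + single product -> double product + released group; partner + other mono adduct -> double product + released group; single product -> over-reaction product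

Two numbers in the runs look odd together. At 8.00 min single product makes up 0.655 of the starting material lost in the north-east run and 0.601 in the north-west run, yet the north-west run was charged with 5.00 times the partner. The ratio moves with the clock: in the north-west run it falls from 0.778 at 4.00 min to 0.601 at 8.00 min, which these readings give as a first-order loss of 0.0644 min⁻¹.

So the reckoning has a large term and a correction. The large term is the starting material lost, from the integrated second-order law, counting one partner per starting material lost. The correction is the survival share, single product over starting material lost (the selectivity on converted starting material), carried from the last north-west reading to 10 min and laid on each flask: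

rate = k · c(starting material) · c(partner), with k = 1.86 M⁻¹ min⁻¹

survival share = 0.529

gamma: 63.1% lost, single product 33.4%

alpha: 55.4% lost, single product 29.3%

eta: 53.7% lost, single product 28.4%

delta: 25.5% lost, single product 13.5%

The forecast gives the same order, gamma > alpha > eta > delta, but higher values than this reckoning: 34.5% (32% to 37%) for gamma and 15.1% (13.5% to 16.8%) for delta. Its ground is that the share “falls at a similar first-order rate in both runs”.

The flasks give gamma > alpha > eta > delta, with gamma at 33.0% and delta at 14.8%.

    starting material + partner → single product + released group (k = 1.80 M⁻¹ min⁻¹)
    starting material + partner → other mono adduct + released group (k = 0.0677 M⁻¹ min⁻¹)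
    partner + single product → double product + released group (k = 0.0215 M⁻¹ min⁻¹)
    partner + other mono adduct → double product + released group (k = 0.0369 M⁻¹ min⁻¹)
    single product → over-reaction product (k = 0.0901 min⁻¹)

Gamma keeps 37% of its starting material at 10 min, so its survival share is 0.524, against the 0.529 carried from the north-west run. The neighbour flask is gamma charged with 0.26 M of starting material, which makes 0.462 equiv of partner. The same law gives 44.2% lost, and the share turns that into 23.4% of single product. That neighbour flask keeps 55.8% of its starting material and holds 21.6% of single product.

Readings and results stem from a simulated flask with constants of no real substance.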